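(All runs stem from a simulated flask on assumed constants, and the scatter is random.)

- The constants of this flask are hidden, so I freeze what looks steady in Saturday's readings, which follow this same flask, and draw its curve from one time constant.

| setting | Saturday's | flask |
|---|---|---|
| substrate | 2.2 M | 2.2 M |
| gas phase | 78 mM (held) | 78 mM (held) |
| free catalyst | 0.5 mol% | 0.5 mol% |
| remark | the very flask that is asked about, followed so far |  |
| time |  | 40 h |

Saturday's run (percent of the substrate charged)

| time / h | product / % | substrate / % |
|---|---|---|
| 1.33 | 3.4 | 99.2 |
| 2.00 | 3.0 | 95.8 |
| 4.00 | 6.6 | 94.5 |
| 6.00 | 10.1 | 90.9 |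
| 10.0 | 14.0 | 86.4 |
| 15.0 | 18.1 | 79.6 |

(standard deviation of a reading: 1 percentage point)

- at the start none of the gas phase is in solution

1. amount of product at 40 h, in percent of the substrate charged
2. the change that raises the amount of product at 40 h, in percent of the substrate charged most ("none" if none brings more than 2 percentage points) (birch / oak / maple / none)
3. amount of product at 40 h, in percent of the substrate charged, after birch

- birch: doubling the transfer coefficient of the gas phase, all else as stated
- oak: doubling the amount of free catalyst, all else as stated
- maple: doubling the saturation concentration of gas phase, all else as stated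

- Product and lost substrate follow each other through Saturday's readings, each with a scatter of 1 percentage point, so I average them, which gives a conversion of 9.60 % at 6.00 h and 19.3 % at 15.0 h.
- The readings show no lag, so I hold the gas steady and treat the substrate as pseudo-first-order, with ln(c_substrate) falling at a pace s; this pace averages 0.0168 h⁻¹ up to 6.00 h but 0.0125 h⁻¹ afterwards, so the pace itself decays.
- Taking that decay as exponential, the midpoints of the two stretches, 7.50 h apart, give 25.6 h, the life of the working catalyst, and this is a reading that carries the scatter.
- In this flask, my curve starts with a pace of 0.0189 h⁻¹, bends at one life with product at 26.3 %, reaches 0.382 in the logarithm, so 31.8 % of product, at 40 h, and runs towards a level of 38.4 %.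
- I expect s to scale with the catalyst, so my curve for oak has twice that logarithm and 53.5 % of product, which makes oak my choice, and as Saturday's readings show no lag I expect little from birch.
- The forecast says 29 %, maple and 32 %, reasoning that “Both transfer and reaction scale with dissolved gas”.
- This flask gives 33.7 %; oak is best, gaining 22 points against 6.4 points for maple and 0.62 points for birch, which reaches 34.3 %.

    gas phase ⇌ dissolved gas, rate k1*(csat - [dissolved gas]) (kL = 9.40 × 10⁻⁴ s⁻¹)
    substrate + dissolved gas + free catalyst → free catalyst + product (k = 0.00690 M⁻² s⁻¹)
    dissolved gas → decomposed reagent (k = 2.00 × 10⁻⁵ s⁻¹)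
    dissolved gas + free catalyst → spent catalyst (k = 1.40 × 10⁻⁴ M⁻¹ s⁻¹)

- This flask loses its catalyst as spent catalyst: with that step taken away it gives 52.2 % instead of 33.7 %, the largest single effect, though a part of what is missing. The life puts free catalyst at 21.0 % at 40.0 h, and this flask holds 24.2 %. For the neighbour flask with 2 mol%, the same life and the logarithm scaled by 4.00 give 78.3 %, and that flask gives 79.0 %.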